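The route rests on cutting the O1–C8a bond of the pyran ring. C8a lies para to the acyl-bearing C6 on the benzene ring, and O1 sits on the fully substituted C2. A bromide placed at C8a and a tertiary alcohol with no carbinol hydrogen can therefore be joined by palladium, with no choice to be made among the three ring oxygens. One operation closes the pyran ring and fixes the chromene isomer. The precursor is a 4-bromo-isobutyrophenone with a (Z)-3-hydroxy-3-methylbut-1-enyl chain next to bromine and two methoxymethyl-protected phenols flanking the ketone. Deprotection and a Mannich/o-quinone methide union with the pyrone half at C8 finish the target.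

Key step: step 8

Remark on the design: chromene numbering is used for the ring atoms throughout, also in open-chain precursors. The phenols at C5 and C7 pass through the key step as methoxymethyl (MOM) ethers, not as methyl ethers.
- The carbonyl oxygen of the C6 ketone can face only one of its two ortho oxygens, so a boron trihalide gets chelation help for one methyl ether only.
- Forcing off the second methyl ether would expose the aryl tert-allyl ether O1–C2 of the chromene to a strong Lewis acid. The danger is ring opening and re-closure onto the C5 oxygen.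
- The commercial dimethyl ether is therefore exchanged early, on a robust bromo-iodo ketone, and the late deprotection needs only catalytic acid in methanol.

Assumption: the pyrone half is not taken as a catalogue compound and is made in two steps from methyl 3-oxopentanoate.

Step 1
Reactants: 1 4-bromo-2,6-dimethoxybenzaldehyde; 2 isopropylmagnesium chloride
Product: 3 (±)-1-(4-bromo-2,6-dimethoxyphenyl)-2-methylpropan-1-ol
Conditions: 2 (1.2 equiv), THF, −20 → 0 °C; sat. aq NH4Cl
Reagents that add atoms: isopropylmagnesium chloride (2), CC(C)[Mg]Cl
Why: Grignard 1,2-addition to the aldehyde is far faster than bromine–magnesium exchange on this aryl bromide at low temperature, and the new carbinol centre is left racemic because step 2 erases it.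

Step 2
Reactants: 3 (±)-1-(4-bromo-2,6-dimethoxyphenyl)-2-methylpropan-1-ol
Product: 4 1-(4-bromo-2,6-dimethoxyphenyl)-2-methylpropan-1-one
Conditions: Dess–Martin periodinane (1.2 equiv), CH2Cl2, 0 °C → rt
Reagents that add atoms: none
Why: Dess–Martin oxidation turns the hindered secondary benzylic alcohol into the aryl isopropyl ketone under near-neutral conditions that touch neither the aryl bromide nor the methyl ethers, and it removes the stereocentre.

Step 3
Reactants: 4 1-(4-bromo-2,6-dimethoxyphenyl)-2-methylpropan-1-one
Product: 5 1-(4-bromo-3-iodo-2,6-dimethoxyphenyl)-2-methylpropan-1-one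
Conditions: NIS (1.05 equiv), TFA (0.5 equiv), MeCN, rt, dark
Reagents that add atoms: N-iodosuccinimide, O=C1CCC(=O)N1I
Why: In this electrophilic aromatic iodination the two free ring positions are equivalent, each ortho to one methoxy group, para to the other and next to bromine, so acid-activated NIS has only one possible site, and one equivalent plus the added crowding should hold it at mono-iodination.

Step 4
Reactants: 5 1-(4-bromo-3-iodo-2,6-dimethoxyphenyl)-2-methylpropan-1-one
Product: 6 1-(4-bromo-2,6-dihydroxy-3-iodophenyl)-2-methylpropan-1-one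
Conditions: BBr3 (3.5 equiv), CH2Cl2, −78 °C → rt; ice water
Reagents that add atoms: none
Why: Boron tribromide ether cleavage (complexation at oxygen, then SN2 attack of bromide on methyl) removes both aryl methyl ethers, with chelation to the ketone speeding the first and excess reagent at room temperature taking the second, on a substrate that has no acid-labile group yet.

Step 5
Reactants: 6 1-(4-bromo-2,6-dihydroxy-3-iodophenyl)-2-methylpropan-1-one
Product: 7 1-[4-bromo-3-iodo-2,6-bis(methoxymethoxy)phenyl]-2-methylpropan-1-one
Conditions: NaH (2.4 equiv), DMF, 0 °C; MOMCl (3 equiv), 0 °C → rt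
Reagents that add atoms: chloromethyl methyl ether (MOMCl), COCCl
Why: Williamson-type O-alkylation of the bis-phenoxide with the small, very reactive MOMCl overcomes hydrogen bonding and crowding next to the ketone and installs acetals that are inert to base, palladium and hydrogen but fall to mild protic acid.

Step 6
Reactants: 7 1-[4-bromo-3-iodo-2,6-bis(methoxymethoxy)phenyl]-2-methylpropan-1-one; 8 2-methylbut-3-yn-2-ol
Product: 9 1-[4-bromo-3-(3-hydroxy-3-methylbut-1-yn-1-yl)-2,6-bis(methoxymethoxy)phenyl]-2-methylpropan-1-one
Conditions: 8 (1.3 equiv), PdCl2(PPh3)2 (3 mol %), CuI (6 mol %), Et3N/THF, 40 °C, degassed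
Reagents that add atoms: 2-methylbut-3-yn-2-ol (8), CC(C)(O)C#C
Why: The Sonogashira coupling is chemoselective because zerovalent palladium inserts into the C–I bond much faster than into the neighbouring C–Br bond at mild temperature, and the slim copper acetylide tolerates the two ortho substituents.

Step 7
Reactants: 9 1-[4-bromo-3-(3-hydroxy-3-methylbut-1-yn-1-yl)-2,6-bis(methoxymethoxy)phenyl]-2-methylpropan-1-one
Product: 10 1-{4-bromo-3-[(Z)-3-hydroxy-3-methylbut-1-en-1-yl]-2,6-bis(methoxymethoxy)phenyl}-2-methylpropan-1-one
Conditions: H2 (1 atm), Pd/CaCO3 poisoned with Pb(OAc)2 (Lindlar catalyst), quinoline, EtOAc, rt, stopped after one equivalent of H2; Et3N-deactivated silica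
Reagents that add atoms: none
Why: Lindlar semihydrogenation delivers both hydrogens to one face of the adsorbed alkyne (syn addition), which sets the Z geometry, while lead and quinoline poisoning suppress over-reduction and hydrogenolysis of the C–Br bond.

Step 8
Reactants: 10 1-{4-bromo-3-[(Z)-3-hydroxy-3-methylbut-1-en-1-yl]-2,6-bis(methoxymethoxy)phenyl}-2-methylpropan-1-one
Product: 11 1-[5,7-bis(methoxymethoxy)-2,2-dimethyl-2H-chromen-6-yl]-2-methylpropan-1-one
Conditions: Pd(OAc)2 (4 mol %), 2-(di-tert-butylphosphino)-1,1'-binaphthyl (5 mol %), Cs2CO3 (1.5 equiv), toluene, 70 °C, Ar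
Reagents that add atoms: none
Why: Pd(OAc)2 is reduced in the flask to zerovalent palladium, which inserts into the C8a–Br bond (helped by the para acyl group); carbonate then deprotonates the side-chain hydroxyl, the alkoxide takes the place of bromide on divalent palladium, and C–O reductive elimination releases 11 and the zerovalent catalyst. The closest known reaction type is the Buchwald–Hartwig-type intramolecular etherification of aryl bromides with tertiary alcohols, which gives chromans and related oxygen heterocycles. The pyran ring closes by ring-contracting reductive elimination from a seven-membered oxapalladacycle (Pd, C8a, C4a, C4, C3, C2, O1), a six-membered closure in which the Z alkene and the geminal methyl groups keep the oxygen near the metal. No stereocentre is formed, and the Z geometry from step 7 becomes the endocyclic C3=C4 bond. The step needs site selectivity for O1 and chemoselectivity for C–O coupling over hydrodebromination: the first is secured because bromide marks C8a and both phenols are masked, the second because C2 carries no hydrogen for β-hydride elimination and the bulky, electron-rich phosphine speeds reductive elimination. The weak carbonate base leaves the hindered isopropyl ketone un-enolised, so α-arylation should not compete.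

Step 9
Reactants: 11 1-[5,7-bis(methoxymethoxy)-2,2-dimethyl-2H-chromen-6-yl]-2-methylpropan-1-one
Product: 12 1-(5,7-dihydroxy-2,2-dimethyl-2H-chromen-6-yl)-2-methylpropan-1-one
Conditions: p-TsOH·H2O (0.2 equiv), MeOH, 45 °C, dark
Reagents that add atoms: none
Why: Acid-catalysed acetal exchange (MOM cleavage) in methanol is eased by the neighbouring carbonyl group, turns the acetal carbon into volatile dimethoxymethane so that no free formaldehyde meets the nucleophilic C8, and is mild enough for the 2,2-dimethylchromene.

Step 10
Reactants: 13 methyl 3-oxopentanoate; 14 N-methoxy-N-methylpropanamide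
Product: 16 (±)-methyl 4-methyl-3,5-dioxoheptanoate, via sodium lithium dienolate 15 (not isolated)
Conditions: NaH (1.1 equiv), THF, 0 °C; n-BuLi (1.05 equiv), 0 °C; 14 (1.0 equiv), 0 °C → rt; aq HCl
Reagents that add atoms: N-methoxy-N-methylpropanamide (14), CCC(=O)N(C)OC
Why: γ-Acylation of a β-keto ester dianion (Claisen-type) takes place at the more basic terminal carbanion, the chelated tetrahedral adduct of the Weinreb amide prevents over-addition, and the new C4 centre is racemic, enolisable and lost in step 11.

Step 11
Reactants: 16 (±)-methyl 4-methyl-3,5-dioxoheptanoate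
Product: 17 6-ethyl-4-hydroxy-5-methyl-2H-pyran-2-one
Conditions: DBU (1.0 equiv), toluene, reflux; aq HCl
Reagents that add atoms: none
Why: In this base-mediated lactonisation of a 3,5-dioxo ester the enolate oxygen at C5 attacks the methyl ester in a 6-exo-trig acyl substitution, and tautomerisation gives the stable 4-hydroxy-2-pyrone.

Step 12
Reactants: 12 1-(5,7-dihydroxy-2,2-dimethyl-2H-chromen-6-yl)-2-methylpropan-1-one; 18 N,N-dimethylmethyleneiminium iodide (Eschenmoser's salt); 17 6-ethyl-4-hydroxy-5-methyl-2H-pyran-2-one
Product: 21 3-{[5,7-dihydroxy-2,2-dimethyl-6-(2-methylpropanoyl)-2H-chromen-8-yl]methyl}-6-ethyl-4-hydroxy-5-methyl-2H-pyran-2-one, via Mannich base 19 (not isolated), via o-quinone methide 20 (not isolated)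
Conditions: 18 (1.0 equiv), MeCN, 0 °C → rt; then 17 (1.2 equiv), NaOAc (1.1 equiv), 80 °C, dark
Reagents that add atoms: N,N-dimethylmethyleneiminium iodide (18), C[N+](C)=C.[I-]; 6-ethyl-4-hydroxy-5-methyl-2H-pyran-2-one (17), CCc1oc(=O)cc(O)c1C
Why: A phenolic Mannich reaction at C8, the only free ring carbon, followed by thermal loss of dimethylamine gives an o-quinone methide across C7–C8 that is captured by Michael addition of the best nucleophile present, C3 of the pyrone, so the methylene carbon is placed on the chromene first and symmetrical pyrone dimers are avoided; no stereocentre is formed.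

Compound list
1 | 4-bromo-2,6-dimethoxybenzaldehyde | COc1cc(Br)cc(OC)c1C=O | starting material
2 | isopropylmagnesium chloride | CC(C)[Mg]Cl | starting material
3 | (±)-1-(4-bromo-2,6-dimethoxyphenyl)-2-methylpropan-1-ol (racemic) | CC(C)C(O)c1c(OC)cc(Br)cc1OC | intermediate
4 | 1-(4-bromo-2,6-dimethoxyphenyl)-2-methylpropan-1-one | CC(C)C(=O)c1c(OC)cc(Br)cc1OC | intermediate
5 | 1-(4-bromo-3-iodo-2,6-dimethoxyphenyl)-2-methylpropan-1-one | CC(C)C(=O)c1c(OC)cc(Br)c(I)c1OC | intermediate
6 | 1-(4-bromo-2,6-dihydroxy-3-iodophenyl)-2-methylpropan-1-one | CC(C)C(=O)c1c(O)cc(Br)c(I)c1O | intermediate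
7 | 1-[4-bromo-3-iodo-2,6-bis(methoxymethoxy)phenyl]-2-methylpropan-1-one | CC(C)C(=O)c1c(OCOC)cc(Br)c(I)c1OCOC | intermediate
8 | 2-methylbut-3-yn-2-ol | CC(C)(O)C#C | starting material
9 | 1-[4-bromo-3-(3-hydroxy-3-methylbut-1-yn-1-yl)-2,6-bis(methoxymethoxy)phenyl]-2-methylpropan-1-one | CC(C)C(=O)c1c(OCOC)cc(Br)c(C#CC(C)(C)O)c1OCOC | intermediate
10 | 1-{4-bromo-3-[(Z)-3-hydroxy-3-methylbut-1-en-1-yl]-2,6-bis(methoxymethoxy)phenyl}-2-methylpropan-1-one | CC(C)C(=O)c1c(OCOC)cc(Br)c(/C=C\C(C)(C)O)c1OCOC | intermediate
11 | 1-[5,7-bis(methoxymethoxy)-2,2-dimethyl-2H-chromen-6-yl]-2-methylpropan-1-one | CC(C)C(=O)c1c(OCOC)cc2OC(C)(C)C=Cc2c1OCOC | intermediate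
12 | 1-(5,7-dihydroxy-2,2-dimethyl-2H-chromen-6-yl)-2-methylpropan-1-one | CC(C)C(=O)c1c(O)cc2OC(C)(C)C=Cc2c1O | intermediate
13 | methyl 3-oxopentanoate | CCC(=O)CC(=O)OC | starting material
14 | N-methoxy-N-methylpropanamide | CCC(=O)N(C)OC | starting material
15 | sodium lithium dienolate (dianion) of methyl 3-oxopentanoate | [Na+].[Li+].CC=C([O-])C=C([O-])OC | intermediate
16 | (±)-methyl 4-methyl-3,5-dioxoheptanoate (racemic, enolisable) | CCC(=O)C(C)C(=O)CC(=O)OC | intermediate
17 | 6-ethyl-4-hydroxy-5-methyl-2H-pyran-2-one | CCc1oc(=O)cc(O)c1C | intermediate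
18 | N,N-dimethylmethyleneiminium iodide (Eschenmoser's salt) | C[N+](C)=C.[I-] | starting material
19 | 1-{8-[(dimethylamino)methyl]-5,7-dihydroxy-2,2-dimethyl-2H-chromen-6-yl}-2-methylpropan-1-one | CC(C)C(=O)c1c(O)c(CN(C)C)c2OC(C)(C)C=Cc2c1O | intermediate
20 | 5-hydroxy-2,2-dimethyl-8-methylidene-6-(2-methylpropanoyl)-2H-chromen-7(8H)-one | C=C1C(=O)C(C(=O)C(C)C)=C(O)C2=C1OC(C)(C)C=C2 | intermediate
21 | 3-{[5,7-dihydroxy-2,2-dimethyl-6-(2-methylpropanoyl)-2H-chromen-8-yl]methyl}-6-ethyl-4-hydroxy-5-methyl-2H-pyran-2-one | CCc1oc(=O)c(Cc2c(O)c(C(=O)C(C)C)c(O)c3c2OC(C)(C)C=C3)c(O)c1C | target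

Total step count: 12. Longest linear sequence: 10 steps (steps 1–9 and 12). The pyrone branch (steps 10 and 11) is convergent.

Steps most likely to fail

Step 8. Slow C–O reductive elimination would leave room for hydrodebromination, Z-to-E isomerisation of the side-chain alkene, or β-carbon scission of the tertiary alkoxide on palladium. The fallback reverses the order in which the two C–O bonds of O1 are made.
- It sets out from 10. Miyaura borylation (B2pin2, PdCl2(dppf), KOAc, dioxane, 80 °C) should give the aryl pinacol boronate F1.
- Oxidation with NaBO3·4H2O in THF/H2O at rt should give the C8a phenol F2.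
- Gentle warming with catalytic PPTS in toluene should close O1–C2 with loss of water, by capture of the allyl cation or by o-quinone methide formation and oxa-6π closure. This comes back to the route at 11.
- The C8a hydroxyl is the only free phenol, so the position of O1 stays fixed.

Step 12. The o-quinone methide could self-condense, or the methylene unit could be transferred between partners, which would erode the cross-coupling in favour of symmetrical dimers. The fallback replaces o-quinone methide chemistry by a reductive alkylation.
- It sets out from 12. Vilsmeier–Haack formylation (POCl3, DMF, EtOAc, rt; aqueous hydrolysis) at the only free ring carbon should give 5,7-dihydroxy-2,2-dimethyl-6-(2-methylpropanoyl)-2H-chromene-8-carbaldehyde F3.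
- A three-component organocatalytic reductive alkylation with 17, Hantzsch ester and L-proline (EtOH or CH2Cl2, rt) passes through the Knoevenagel adduct F4.
- That adduct is reduced by hydride transfer as it forms, and the sequence comes back to the route at 21.

Step 7. Possible failures are over-reduction to the saturated chain, stalled hydrogen uptake at the crowded alkyne, and loss of bromine on the catalyst surface. The fallback brings in the alkene with its geometry already set.
- Et3B-initiated radical hydrostannylation of 8 with Bu3SnH at low temperature (kinetic anti addition, any E isomer removed by chromatography) should give (Z)-2-methyl-4-(tributylstannyl)but-3-en-2-ol F5.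
- Setting out from 7, Stille coupling at the C–I bond (Pd(PPh3)4, CuI as co-catalyst, DMF, 45 °C) proceeds with retention of alkene geometry. It comes back to the route at 10 and bypasses 9.

Further compounds
F1 | step 8 | 1-{3-[(Z)-3-hydroxy-3-methylbut-1-en-1-yl]-2,6-bis(methoxymethoxy)-4-(4,4,5,5-tetramethyl-1,3,2-dioxaborolan-2-yl)phenyl}-2-methylpropan-1-one | CC(C)C(=O)c1c(OCOC)cc(B2OC(C)(C)C(C)(C)O2)c(/C=C\C(C)(C)O)c1OCOC
F2 | step 8 | 1-{4-hydroxy-3-[(Z)-3-hydroxy-3-methylbut-1-en-1-yl]-2,6-bis(methoxymethoxy)phenyl}-2-methylpropan-1-one | CC(C)C(=O)c1c(OCOC)cc(O)c(/C=C\C(C)(C)O)c1OCOC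
F3 | step 12 | 5,7-dihydroxy-2,2-dimethyl-6-(2-methylpropanoyl)-2H-chromene-8-carbaldehyde | CC(C)C(=O)c1c(O)c(C=O)c2OC(C)(C)C=Cc2c1O
F4 | step 12 | 3-{[5,7-dihydroxy-2,2-dimethyl-6-(2-methylpropanoyl)-2H-chromen-8-yl]methylidene}-6-ethyl-5-methyl-2H-pyran-2,4(3H)-dione (alkene geometry not defined) | CCC1=C(C)C(=O)C(=Cc2c(O)c(C(=O)C(C)C)c(O)c3c2OC(C)(C)C=C3)C(=O)O1
F5 | step 7 | (Z)-2-methyl-4-(tributylstannyl)but-3-en-2-ol | CCCC[Sn](CCCC)(CCCC)/C=C\C(C)(C)O
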